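The furan ring itself is disconnected, biomimetically, at both C–O bonds. O1 and its neighbours C2 (bearing CH2CO2Me) and C5 (bearing C16H33) are traced to a cis-3,6-disubstituted 3,6-dihydro-1,2-dioxine, the Plakortis-type cyclic peroxide, and this to singlet oxygen plus an acyclic (3E,5E)-dienoate. The key step converts methyl (3E,5E)-docosa-3,5-dienoate in one pot into the 2,5-disubstituted furan by [4+2] photooxygenation, Kornblum–DeLaMare rearrangement and dehydration. The unsubstituted C3–C4 edge of the furan is the former central bond of the diene, so the 2,5-pattern cannot be scrambled. The precursor is a linear C22 ester made by one Heck coupling.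

Key step: step 3

Remark: the target has no stereocentre and is achiral, so the SMILES defines a single compound and no enantiocontrol is needed. Only alkene geometry in the intermediates has to be controlled; the transient stereocentres of 6–8 form racemic and are erased on aromatisation.

Step 1
Reactants: 1 octadec-1-yne
Product: 3 (E)-1-iodooctadec-1-ene, via (E)-octadec-1-enylzirconocene chloride 2 (not isolated)
Conditions: Cp2Zr(H)Cl (1.2 equiv), THF, rt, dark; then I2 (1.2 equiv), 0 °C
Reagents that add atoms: iodine (I2), SMILES: II
Why: Schwartz hydrozirconation adds Zr–H syn across the terminal alkyne with zirconium at the terminal carbon, and iodinolysis of the C–Zr bond proceeds with retention, so the (E)-iodide should form as a single isomer.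

Step 2
Reactants: 3 (E)-1-iodooctadec-1-ene; 4 methyl but-3-enoate (3 equiv)
Product: 5 methyl (3E,5E)-docosa-3,5-dienoate
Conditions: Pd(OAc)2 (5 mol %), Ag2CO3 (1 equiv), MeCN, rt to 40 °C, dark
Reagents that add atoms: none
Why: Mizoroki–Heck vinylation under Jeffery-type silver conditions: oxidative addition with retention, carbopalladation at the terminal carbon of 4 and syn β-hydride elimination of the allylic C4–H should give the conjugated (E,E)-diene, while the silver salt removes iodide and H–Pd quickly and so suppresses migration of the diene towards the ester.

Step 3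
Reactants: 5 methyl (3E,5E)-docosa-3,5-dienoate
Product: 9 methyl 2-(5-hexadecylfuran-2-yl)acetate, via cis-3,6-dihydro-1,2-dioxine endoperoxide 6 (not isolated), via methyl (Z)-3-hydroxy-6-oxodocos-4-enoate 7 (not isolated), via methyl (Z)-6-hydroxy-3-oxodocos-4-enoate 8 (not isolated)
Conditions: O2 (1 atm), tetraphenylporphyrin (1 mol %), CH2Cl2, white LED, 0 °C; then N2 purge, dark, Et3N (0.2 equiv), 0 °C to rt; then Amberlyst-15 (H+ form), rt
Reagents that add atoms: dioxygen (as singlet oxygen), SMILES: O=O
Why: Photosensitised singlet oxygen adds suprafacially across C3 and C6 of the s-cis (E,E)-diene in a concerted [4+2] cycloaddition (the dioxine ring closes as a six-membered cycloadduct, cis-configured 6), placing one oxygen on each future furan α-carbon. Triethylamine then removes either of the two allylic O–CH protons with heterolysis of the weak O–O bond (Kornblum–DeLaMare rearrangement) to give the cis-γ-hydroxy enones 7 and 8, whose Z-alkene is inherited from the ring. In each, the hydroxyl adds to the ketone carbonyl in a 5-exo-trig closure and acid-catalysed loss of water aromatises the ring, so both regioisomers converge on the same furan. The closest known reaction type is the photooxygenation of 1,4-disubstituted 1,3-dienes to 3,6-dihydro-1,2-dioxines followed by base/acid conversion into 2,5-disubstituted furans, which is also the presumed biogenetic link between Plakortis cyclic peroxides and furanylacetates. No stereocentre survives in the product, so the cis relationship in 6 and the carbinol centres of 7 and 8 need no control. The selectivity required is [4+2] over the ene reaction at the C2 and C7 methylenes and over oxidation of the product furan; it is secured by the (E,E)-1,4-dialkyl diene, which reaches the s-cis conformer easily, by low temperature, and by removing light and oxygen before the base is added.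

Compound list
1 | octadec-1-yne | CCCCCCCCCCCCCCCCC#C | starting material
2 | (E)-octadec-1-enylzirconocene chloride | CCCCCCCCCCCCCCCC/C=C/[Zr](Cl)(C1C=CC=C1)C1C=CC=C1 | intermediate
3 | (E)-1-iodooctadec-1-ene | CCCCCCCCCCCCCCCC/C=C/I | intermediate
4 | methyl but-3-enoate | C=CCC(=O)OC | starting material
5 | methyl (3E,5E)-docosa-3,5-dienoate | CCCCCCCCCCCCCCCC/C=C/C=C/CC(=O)OC | intermediate
6 | methyl 2-(cis-6-hexadecyl-3,6-dihydro-1,2-dioxin-3-yl)acetate (racemic, one enantiomer drawn) | CCCCCCCCCCCCCCCC[C@@H]1C=C[C@H](CC(=O)OC)OO1 | intermediate
7 | methyl (4Z)-3-hydroxy-6-oxodocos-4-enoate (racemic) | CCCCCCCCCCCCCCCCC(=O)/C=C\C(O)CC(=O)OC | intermediate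
8 | methyl (4Z)-6-hydroxy-3-oxodocos-4-enoate (racemic) | CCCCCCCCCCCCCCCCC(O)/C=C\C(=O)CC(=O)OC | intermediate
9 | methyl 2-(5-hexadecylfuran-2-yl)acetate | CCCCCCCCCCCCCCCCc1ccc(CC(=O)OC)o1 | target

Total step count: 3
Longest linear sequence: 3 steps (1 → 3 → 5 → 9)

Steps most likely to fail

1. Step 3 (key step). The ene reaction of singlet oxygen at the allylic C2 and C7 methylenes, or a sluggish cycloaddition, may outrun the [4+2] addition. The base may also open the peroxide by β-elimination through the ester α-position instead of the Kornblum–DeLaMare pathway. The fallback avoids peroxide chemistry altogether and sets out from 1: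
   - Deprotonation of 1 with n-BuLi in THF at −78 °C should give lithium octadec-1-yn-1-ide F1.
   - After activation with BF3·OEt2, F1 should open commercial methyl 2-(oxiran-2-yl)acetate at its terminal carbon at −78 °C, where the ester is not attacked, to give methyl 3-hydroxydocos-5-ynoate F2.
   - Dess–Martin oxidation should give the alk-3-yn-1-one methyl 3-oxodocos-5-ynoate F3.
   - Cycloisomerisation of F3 with catalytic AuCl3 in MeCN (or ZnCl2 in CH2Cl2) should proceed by 5-endo-dig attack of the ketone oxygen on the activated alkyne followed by proton shift. This returns to the route at 9.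

2. Step 2. β-Hydride elimination towards C2, or re-addition of H–Pd, may move unsaturation into conjugation with the ester, and the alkene geometry may erode. The fallback forms the C4–C5 bond by cross-coupling of two preformed alkenes, so no H–Pd species is involved. It sets out from 3:
   - Zirconium-catalysed hydroboration of but-3-yn-1-ol with pinacolborane should give (E)-4-(4,4,5,5-tetramethyl-1,3,2-dioxaborolan-2-yl)but-3-en-1-ol F4.
   - Suzuki–Miyaura coupling of 3 with F4 (Pd(dppf)Cl2, K3PO4, THF/H2O) should give (3E,5E)-docosa-3,5-dien-1-ol F5.
   - Jones oxidation at 0 °C should give (3E,5E)-docosa-3,5-dienoic acid F6.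
   - Esterification with TMSCHN2 in MeOH/toluene returns to the route at 5.

3. Step 1. Aged Schwartz reagent may give incomplete hydrozirconation, or protodemetalation before iodinolysis may divert material to the terminal alkene. The fallback moves to boron and an ate-complex iodination, and sets out from 1:
   - Hydroboration with neat catecholborane at 70 °C should give 2-[(E)-octadec-1-enyl]-1,3,2-benzodioxaborole F7.
   - Hydrolysis with water should give (E)-octadec-1-enylboronic acid F8.
   - Treatment with aqueous NaOH and then I2 in Et2O at 0 °C should effect iododeboronation with retention. This returns to the route at 3.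

Further compounds
F1 | step 3 | lithium octadec-1-yn-1-ide | [Li+].[C-]#CCCCCCCCCCCCCCCCC
F2 | step 3 | methyl 3-hydroxydocos-5-ynoate (racemic) | CCCCCCCCCCCCCCCCC#CCC(O)CC(=O)OC
F3 | step 3 | methyl 3-oxodocos-5-ynoate | CCCCCCCCCCCCCCCCC#CCC(=O)CC(=O)OC
F4 | step 2 | (E)-4-(4,4,5,5-tetramethyl-1,3,2-dioxaborolan-2-yl)but-3-en-1-ol | OCC/C=C/B1OC(C)(C)C(C)(C)O1
F5 | step 2 | (3E,5E)-docosa-3,5-dien-1-ol | CCCCCCCCCCCCCCCC/C=C/C=C/CCO
F6 | step 2 | (3E,5E)-docosa-3,5-dienoic acid | CCCCCCCCCCCCCCCC/C=C/C=C/CC(=O)O
F7 | step 1 | 2-[(E)-octadec-1-enyl]-1,3,2-benzodioxaborole | CCCCCCCCCCCCCCCC/C=C/B1Oc2ccccc2O1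
F8 | step 1 | (E)-octadec-1-enylboronic acid | CCCCCCCCCCCCCCCC/C=C/B(O)O
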